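Ring A is cut at its two opposite bonds, C2–C3 and C5–C10. This exploits the 1,3-relationship of C3 and C5 across the gem-dimethyl carbon C4 and of C2 and C10 across C1: a C3–C4–C5 unit nucleophilic at both ends (nitronate at C3, aldehyde enamine at C5) meets a C2–C1–C10 unit electrophilic at both ends (δ- and β-carbons of a dienone). In one flask a vinylogous nitro-Michael addition forms C2–C3 and an amine-catalysed Michael addition forms C5–C10, closing ring A and setting the quaternary ring-fusion centre C10. The precursors are 3,3-dimethyl-4-nitrobutanal and 4-methylhexa-3,5-dien-2-one; ring B follows by aldol condensation.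

Key step: step 4

Remark: labdane numbering (C1–C20) and α/β face descriptors are used for ring carbons; the catalyst enantiomer in step 4 is assigned by analogy with its intermolecular Michael additions and would be checked on 11, the antipodal catalyst being used if the mirror-image series forms.

Step 1
Reactants: 1 methyl 3-methylbut-2-enoate; 2 nitromethane
Product: 3 methyl 3,3-dimethyl-4-nitrobutanoate
Conditions: DBU (20 mol %), CH3NO2 (excess), 60 °C
Reagents that add atoms: none
Why: Base-catalysed Michael addition of the nitronate to the β,β-disubstituted enoate builds the quaternary carbon that becomes C4, and no stereocentre is formed.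

Step 2
Reactants: 3 methyl 3,3-dimethyl-4-nitrobutanoate
Product: 4 3,3-dimethyl-4-nitrobutanal
Conditions: i-Bu2AlH (1.2 equiv), CH2Cl2, −78 °C; aq. potassium sodium tartrate
Reagents that add atoms: none
Why: Partial reduction of the ester stops at the aluminium hemiacetal, which is stable at −78 °C and gives the aldehyde on work-up, while the nitro group is left intact.

Step 3
Reactants: 5 (E)-4-methoxypent-3-en-2-one
Product: 7 (E)-4-methylhexa-3,5-dien-2-one, via 5-methoxy-3-methylhexa-1,4-dien-3-ol 6 (not isolated)
Conditions: CH2=CHMgBr, THF, 0 °C; then 1 M HCl, 23 °C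
Reagents that add atoms: vinylmagnesium bromide, C=C[Mg]Br
Why: 1,2-addition of the Grignard reagent to the vinylogous ester and acid-induced hydrolysis and dehydration of the carbinol (alkylative carbonyl transposition) should give the conjugated dienone, whose double-bond geometry does not matter for step 4.

Step 4
Reactants: 4 3,3-dimethyl-4-nitrobutanal; 7 (E)-4-methylhexa-3,5-dien-2-one
Product: 9 (1R,2R,5RS)-2,6,6-trimethyl-5-nitro-2-(2-oxopropyl)cyclohexane-1-carbaldehyde, via open-chain nitro enone 8 (not isolated)
Conditions: DBU (10 mol %), CH2Cl2, 0 → 23 °C; then (R)-2-[diphenyl(trimethylsilyloxy)methyl]pyrrolidine (20 mol %), PhCO2H (30 mol %), 23 °C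
Reagents that add atoms: none
Why: Proposed new method: DBU deprotonates the nitro group of 4, which is far more acidic than the aldehyde, and the nitronate adds to the unhindered δ-carbon C2 of 7 (vinylogous Michael addition), forming C2–C3 and, after reconjugation, enone 8. The secondary amine then turns the aldehyde into its enamine, whose carbon C5 adds to the β-carbon C10 of the enone in a 6-exo-trig closure of ring A, forming C5–C10. The closest known reactions are the base-mediated 1,6-addition of nitroalkanes to δ-unsubstituted dienones and the amine-catalysed intramolecular Michael addition of formyl enones; new are their union in one flask and the β,β-disubstituted acceptor that creates a quaternary centre. C5 and C10 are set together, since the silyloxydiphenylmethyl group of the catalyst shields one face of the enamine and a chair-like transition state with the oxobutenyl arm equatorial should place the C10 methyl group axial and trans to H5. The centre at C3 is not controlled and is removed in step 5. The step needs δ- over β-attack in the first addition and nitronate before enamine reactivity, which the β-methyl group and the late addition of the amine should secure.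

Step 5
Reactants: 9 (1R,2R,5RS)-2,6,6-trimethyl-5-nitro-2-(2-oxopropyl)cyclohexane-1-carbaldehyde
Product: 11 (4aS,8aR)-5,5,8a-trimethyl-4a,5,6,7,8,8a-hexahydronaphthalen-2(1H)-one, via keto aldehyde 10 (not isolated)
Conditions: Bu3SnH (2 equiv), AIBN (cat.), PhMe, 110 °C; then p-TsOH·H2O (20 mol %), 110 °C
Reagents that add atoms: none
Why: Radical denitration (the nitro group served as a traceless activator of C3) followed by acid-catalysed intramolecular aldol condensation of the methyl ketone onto the aldehyde (Robinson-type closure of ring B) should give the enone, in which H5 is γ to the carbonyl and the ring fusion can settle trans.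

Step 6
Reactants: 12 (E)-3-methylpent-2-en-4-yn-1-ol
Product: 13 (E)-3-methylpenta-2,4-dien-1-ol
Conditions: H2 (1 atm), Pd/CaCO3 poisoned with Pb(OAc)2, quinoline, EtOAc, 23 °C
Reagents that add atoms: none
Why: Lindlar semi-hydrogenation reduces only the terminal alkyne to the vinyl group, so the (E)-trisubstituted double bond is retained.

Step 7
Reactants: 13 (E)-3-methylpenta-2,4-dien-1-ol
Product: 14 (E)-1-bromo-3-methylpenta-2,4-diene
Conditions: PBr3 (0.4 equiv), Et2O, −10 °C
Reagents that add atoms: phosphorus tribromide, BrP(Br)Br
Why: SN2 displacement of the phosphite ester of the primary allylic alcohol by bromide keeps the (E)-geometry of the conjugated diene.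

Step 8
Reactants: 11 (4aS,8aR)-5,5,8a-trimethyl-4a,5,6,7,8,8a-hexahydronaphthalen-2(1H)-one; 14 (E)-1-bromo-3-methylpenta-2,4-diene
Product: 16 (12E)-17-norlabda-6,12,14-trien-8-one, via 9α-epimer 15 (not isolated)
Conditions: LiN(i-Pr)2, THF, −78 °C; 14, DMPU, −78 → 0 °C; then NaOCH3 (cat.), CH3OH, 23 °C
Reagents that add atoms: none
Why: Kinetic α′-deprotonation of the cyclohexenone at C9 and SN2 alkylation by the allylic bromide (enolate alkylation) should first place the chain anti to the axial C10 methyl group, and methoxide equilibration next to the ketone then moves it into the equatorial 9β position.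

Step 9
Reactants: 16 (12E)-17-norlabda-6,12,14-trien-8-one
Product: 17 (12E)-labda-6,12,14-trien-8-ol
Conditions: CH3Li, CeCl3, THF, −78 °C
Reagents that add atoms: methyllithium, [Li]C
Why: 1,2-addition of the organocerium reagent to the hindered enone carbonyl (CeCl3 suppresses enolisation) brings in C17, and the configuration of the new carbinol centre C8 is of no consequence because C8 becomes sp2 in step 10.

Step 10
Reactants: 17 (12E)-labda-6,12,14-trien-8-ol
Product: 18 (12E)-labda-7,12,14-trien-6-one
Conditions: pyridinium chlorochromate [C5H5NH][CrO3Cl], NaOAc, 4 Å molecular sieves, CH2Cl2, 23 °C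
Reagents that add atoms: none
Why: Babler–Dauben oxidative transposition, in which the chromate ester of the tertiary allylic alcohol shifts to C6 and is oxidised there, should give the 7-en-6-one with the methyl-bearing C8 in the double bond and no new stereocentre.

Step 11
Reactants: 18 (12E)-labda-7,12,14-trien-6-one
Product: 19 (12E)-7α,8α-epoxylabda-12,14-dien-6-one
Conditions: 30% H2O2, NaOH (aq), CH3OH, 0 → 23 °C
Reagents that add atoms: hydrogen peroxide, OO
Why: Weitz–Scheffer nucleophilic epoxidation touches only the enone and not the side-chain diene, and hydroperoxide should add to C8 from the α face because the β face is screened by the axial C10 methyl group and the 9β chain, which sets C7 and C8.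

Step 12
Reactants: 19 (12E)-7α,8α-epoxylabda-12,14-dien-6-one
Product: 20 (12E)-7α,8α-epoxylabda-12,14-dien-6β-ol
Conditions: NaBH4, CH3OH, 0 °C
Reagents that add atoms: none
Why: Substrate-controlled borohydride reduction, in which hydride reaches the C6 ketone from the α face because the β face is blocked by the syn-axial methyl groups on C4 and C10, should give the axial 6β-alcohol trans to the epoxide.

Step 13
Reactants: 20 (12E)-7α,8α-epoxylabda-12,14-dien-6β-ol
Product: 22 (12E)-labda-12,14-diene-6β,7β,8α-triol, via cyclic carbonate 21 (not isolated)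
Conditions: Cs2CO3, CO2 (1 atm), DMF, 3 Å molecular sieves, 40 °C; then CH3OH, 23 °C
Reagents that add atoms: carbon dioxide, O=C=O
Why: The caesium alkoxide at O6 is carboxylated and the carbonate anion opens the trans-epoxide by intramolecular SN2 attack at C7 (5-exo, inversion to 7β, the tertiary C8–O bond and its α configuration untouched), after which methanolysis of the cyclic carbonate frees the 6β,7β-diol.

Step 14
Reactants: 22 (12E)-labda-12,14-diene-6β,7β,8α-triol
Product: 23 (12E)-6β,8α-dihydroxylabda-12,14-dien-7β-yl acetate
Conditions: Ac2O (1.2 equiv), pyridine, 0 °C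
Reagents that add atoms: acetic anhydride, CC(=O)OC(C)=O
Why: Selective esterification should take the equatorial secondary 7β-hydroxyl in preference to the axial 6β-hydroxyl, which is flanked by two syn-axial methyl groups, and to the tertiary 8α-hydroxyl, with no stereocentre affected.

Compound list
1 | methyl 3-methylbut-2-enoate | CC(C)=CC(=O)OC | starting material
2 | nitromethane | C[N+](=O)[O-] | starting material
3 | methyl 3,3-dimethyl-4-nitrobutanoate | COC(=O)CC(C)(C)C[N+](=O)[O-] | intermediate
4 | 3,3-dimethyl-4-nitrobutanal | O=CCC(C)(C)C[N+](=O)[O-] | intermediate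
5 | (E)-4-methoxypent-3-en-2-one | CO/C(C)=C/C(C)=O | starting material
6 | 5-methoxy-3-methylhexa-1,4-dien-3-ol (as bromomagnesium alkoxide, racemic) | CO/C(C)=C/C(C)(O)C=C | intermediate
7 | (E)-4-methylhexa-3,5-dien-2-one | CC(=O)/C=C(C)/C=C | intermediate
8 | (E)-3,3,7-trimethyl-4-nitro-9-oxodec-7-enal (C3 unassigned) | O=CCC(C)(C)C([N+](=O)[O-])CC/C(C)=C/C(C)=O | intermediate
9 | (1R,2R,5RS)-2,6,6-trimethyl-5-nitro-2-(2-oxopropyl)cyclohexane-1-carbaldehyde (formyl and oxopropyl trans; 5α-H, 10β-CH3; both C3 epimers) | O=C[C@H]1C(C)(C)C([N+](=O)[O-])CC[C@]1(C)CC(C)=O | intermediate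
10 | (1S,2R)-2,6,6-trimethyl-2-(2-oxopropyl)cyclohexane-1-carbaldehyde | O=C[C@H]1C(C)(C)CCC[C@]1(C)CC(C)=O | intermediate
11 | (4aS,8aR)-5,5,8a-trimethyl-4a,5,6,7,8,8a-hexahydronaphthalen-2(1H)-one (trans-fused; 5α-H, 10β-CH3) | C1C(=O)C=C[C@H]2C(C)(C)CCC[C@@]21C | intermediate
12 | (E)-3-methylpent-2-en-4-yn-1-ol | OC/C=C(C)/C#C | starting material
13 | (E)-3-methylpenta-2,4-dien-1-ol | OC/C=C(C)/C=C | intermediate
14 | (E)-1-bromo-3-methylpenta-2,4-diene | BrC/C=C(C)/C=C | intermediate
15 | (12E)-17-nor-9-epi-labda-6,12,14-trien-8-one (9α side chain) | C=C/C(C)=C/C[C@@H]1C(=O)C=C[C@H]2C(C)(C)CCC[C@@]21C | intermediate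
16 | (12E)-17-norlabda-6,12,14-trien-8-one (9β side chain, 5α-H, 10β-CH3) | C=C/C(C)=C/C[C@H]1C(=O)C=C[C@H]2C(C)(C)CCC[C@@]21C | intermediate
17 | (12E)-labda-6,12,14-trien-8-ol (8β-hydroxy epimer shown; either epimer serves) | C=C/C(C)=C/C[C@H]1[C@@](C)(O)C=C[C@H]2C(C)(C)CCC[C@@]21C | intermediate
18 | (12E)-labda-7,12,14-trien-6-one | C=C/C(C)=C/C[C@H]1C(C)=CC(=O)[C@H]2C(C)(C)CCC[C@@]21C | intermediate
19 | (12E)-7α,8α-epoxylabda-12,14-dien-6-one | C=C/C(C)=C/C[C@H]1[C@]3(C)O[C@@H]3C(=O)[C@H]2C(C)(C)CCC[C@@]21C | intermediate
20 | (12E)-7α,8α-epoxylabda-12,14-dien-6β-ol | C=C/C(C)=C/C[C@H]1[C@]3(C)O[C@@H]3[C@@H](O)[C@H]2C(C)(C)CCC[C@@]21C | intermediate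
21 | (12E)-8α-hydroxylabda-12,14-diene-6β,7β-diyl carbonate | C=C/C(C)=C/C[C@H]1[C@](C)(O)[C@H]3OC(=O)O[C@H]3[C@H]2C(C)(C)CCC[C@@]21C | intermediate
22 | (12E)-labda-12,14-diene-6β,7β,8α-triol | C=C/C(C)=C/C[C@H]1[C@](C)(O)[C@@H](O)[C@@H](O)[C@H]2C(C)(C)CCC[C@@]21C | intermediate
23 | (12E)-6β,8α-dihydroxylabda-12,14-dien-7β-yl acetate, (5S,6S,7S,8S,9R,10S) | C=C/C(C)=C/C[C@H]1[C@](C)(O)[C@@H](OC(C)=O)[C@@H](O)[C@H]2C(C)(C)CCC[C@@]21C | target

Total step count: 14. Longest linear sequence: 11 steps (1, 2, 4, 5, 8, 9, 10, 11, 12, 13, 14).

Steps most likely to fail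

Step 4 (bears the label). The ring closure onto the β,β-disubstituted enone may be slow, so that the sequence stalls at the open-chain adduct, or the facial selectivity at C10 may be low. Fallback with known chemistry, setting out from 4 and 7: DBU alone gives the adduct 8, which is isolated. It is cyclised through the aldehyde enolate (DBU, 1 equiv, CH3CN, 60 °C; base-mediated intramolecular Michael addition under thermodynamic control) to racemic trans-nitro keto aldehyde F1. The conditions of step 5 turn this into racemic enone F2, which is resolved by preparative chromatography on a chiral stationary phase; the route is rejoined at 11.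

Step 13. The carbonate anion may fail to reach the hindered C7, or base-induced epoxide migration may run ahead of the opening. Fallback, setting out from 19: the α-keto epoxide is opened at C7 by caesium acetate and acetic acid in DMF, an SN2 substitution at the carbon next to the ketone (C8 is tertiary and cannot compete), to give 7β-acetoxy-8α-hydroxy ketone F5. Luche reduction (NaBH4, CeCl3, CH3OH, −40 °C) from the α face then gives the 6β-alcohol; the route is rejoined at 23.

Step 8. The dienyl bromide may polymerise or scramble by allylic transposition under the strongly basic conditions, and over-alkylation is possible. Fallback, setting out from 11 and 12: PBr3 converts 12 into the sturdier enyne bromide F3. Alkylation of the lithium enolate of 11 and methoxide equilibration as in step 8 give enyne ketone F4, and Lindlar semi-hydrogenation of its terminal alkyne forms the diene; the route is rejoined at 16.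

Further compounds
F1 | step 4 | racemic trans-2,6,6-trimethyl-5-nitro-2-(2-oxopropyl)cyclohexane-1-carbaldehyde | O=C[C@H]1C(C)(C)C([N+](=O)[O-])CC[C@]1(C)CC(C)=O.O=C[C@@H]1C(C)(C)C([N+](=O)[O-])CC[C@@]1(C)CC(C)=O
F2 | step 4 | racemic trans-5,5,8a-trimethyl-4a,5,6,7,8,8a-hexahydronaphthalen-2(1H)-one | C1C(=O)C=C[C@H]2C(C)(C)CCC[C@@]21C.C1C(=O)C=C[C@@H]2C(C)(C)CCC[C@]21C
F3 | step 8 | (E)-5-bromo-3-methylpent-3-en-1-yne | BrC/C=C(C)/C#C
F4 | step 8 | (12E)-17-norlabda-6,12-dien-14-yn-8-one | C#C/C(C)=C/C[C@H]1C(=O)C=C[C@H]2C(C)(C)CCC[C@@]21C
F5 | step 13 | (12E)-7β-acetoxy-8α-hydroxylabda-12,14-dien-6-one | C=C/C(C)=C/C[C@H]1[C@](C)(O)[C@@H](OC(C)=O)C(=O)[C@H]2C(C)(C)CCC[C@@]21C
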